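**Remarks on the chemistry**

- Germacrane numbering is used: ring carbons C1–C10, C14 is the methyl on C10, C15 the methyl on C4, and C11, C12 (carbonyl) and C13 (CH2O) are the lactone carbons.
- The C8 ester is read from the SMILES as the tiglate, (E)-2-methylbut-2-enoate.
- C7 is trigonal in the target, so its carbinol configuration in the intermediates is free. It is taken as it comes from D-xylonolactone, so 16 and 17 are the C7 epimers of the ribo-configured compounds one would first write down.
- The 4-methoxybenzyl (PMB) group sits on O7 and triethylsilyl on O6. A benzyl-type ether on O6 could chelate samarium in the ring closure and would then favour the wrong C5 epimer (see step 14).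
- D-Xylono-1,4-lactone (1) and methyl 2-(dimethoxyphosphoryl)acrylate (23) are taken as purchasable; 1 is otherwise one oxidation from D-xylose.

## Analysis of the target

The target 33 is a germacranolide: a ten-membered carbocycle (C1–C10) fused across C6–C7 to a butenolide (C7=C11, C12 carbonyl, ring oxygen on C6) and across C4–C5 to an oxirane. The ring carries a (9Z)-trisubstituted olefin (C9=C10 with the C14 methyl), a free allylic hydroxyl at C1, a tiglate at C8, the acetoxymethyl carbon C13 on C11 and the C15 methyl on C4. There are five stereocentres: C1 (S), C4 (R), C5 (R), C6 (S) and C8 (S). C4 and C5 form a trans-epoxide (C3 and C6 on opposite sides), C5 and C6 are contiguous, and C8 and C1 flank the Z-olefin. C7 lies between two oxygenated stereocentres but is trigonal, so its configuration in any precursor is without consequence. The sensitive points are the trisubstituted epoxide (acid, transannular attack by the 9,10-olefin), two different acyl groups that can migrate (O8 to O1 across the Z-olefin), possible relactonization from O6 to O8, and the acidic C6–H and C8–H next to the butenolide. The difficulty is to close a medium ring that carries differentiated oxygens on C1, C4, C5, C6 and C8 and to relay stereochemistry across it. The strategy rests on the vicinal pair C4 (methyl and oxygen) and C5 (oxygen and hydrogen): this is the retron of a pinacol coupling between a C4 methyl ketone and a C5 aldehyde, and the erythro (cis) 4,5-diol becomes the trans-epoxide when O4 displaces an activated O5 with inversion at C5.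

## Retrosynthetic reasoning

**Acyl groups and the C1 hydroxyl (33 back to 28).** The esters are the most fragile parts of 33, so they are introduced last. The C1 silyl ether of 32 is cleaved at the end; the acetate comes from the C13 alcohol 31, which is unmasked from the PMB ether 30. The tiglate of 30 is placed on the C8 alcohol 29, obtained from the silyl ether 28. Cutting the C–O acyl bonds here means the ring closure and the butenolide synthesis only have to tolerate ethers.

**Butenolide (28 back to 22 and 26).** The C7=C11 double bond and the C12–O6 ester bond are cut. This leads to the α-hydroxy ketone 22 and the phosphonoacetic acid 26, which already carries C13 as a PMB ether. Forward, esterification gives 27 and an intramolecular Horner–Wadsworth–Emmons reaction closes the five-membered ring. This cut is chosen because a C7 ketone with a C6 hydroxyl is the pattern a differentiated polyol can deliver, and because the phosphonate is far more acidic than the ketone, so a weak base suffices. Acid 26 comes from the acrylate 23 and the alcohol 24 through ester 25.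

**C7 ketone and C6 hydroxyl (22 back to 19).** The ketone 21 is the oxidation product of alcohol 20, which is set free from the PMB ether 19; the C6 hydroxyl of 22 is then released from its triethylsilyl ether. The order of release (O7, then O6, then O8, then O1) dictates the protecting groups: PMB, triethylsilyl, tert-butyldimethylsilyl, tert-butyldiphenylsilyl.

**Epoxide (19 back to 17).** The C5–O bond of the oxirane is cut. The epoxide comes from the mesylate 18 of the cis-diol 17 by attack of O4 on C5 with inversion. The tertiary and secondary hydroxyls are told apart by reactivity alone.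

**Ten-membered ring (17 back to 16).** The C4–C5 bond is cut. This is the only ring bond whose two ends are both oxygenated in the target, so both carbons can be carbonyl carbons in the open chain. Forward, a samarium-mediated reductive coupling of the keto-aldehyde 16 must close the ring and set C4 and C5. The gain is that C1, C6 and C8 can be set in an acyclic chain beforehand.

**Ketone and aldehyde of 16 (16 back to 13).** The aldehyde comes from the primary alcohol 15 and the methyl ketone from the terminal alkene of 14 by Wacker oxidation. Alcohol 14 arises from the cyclic acetal 13 by reductive opening, which in one step frees O5 and leaves the PMB group on O7.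

**C1 stereocentre and C1–C2 bond (13 back to 9 and 10).** The silyl ether 13 comes from the alcohol 12, which is the product of a reagent-controlled (CBS) reduction of the Z-enone 11. The C1–C2 bond is cut to the Weinreb amide 9 and the butenyl Grignard reagent 10; the alkene of 10 is the masked methyl ketone.

**C9=C10 olefin (9 back to 6 and 7).** The amide 9 comes from the ester 8, whose Z-trisubstituted double bond is cut to the aldehyde 6 and the phosphonate 7 (Still–Gennari olefination).

**Chiral pool (6 back to 1).** Aldehyde 6 is the reduced Weinreb amide 5. Amide 5 comes from lactone 3 by ring opening (4) and silylation of the hydroxyl that the opening releases, and 3 comes from D-xylono-1,4-lactone 1 by acetalization (2) and silylation. The lactone differentiates all four oxygens without any selective protection of like hydroxyls: O3 and O5 are the only pair that can form a six-membered acetal, O2 is then the only free hydroxyl, and O4 is released alone when the lactone is opened. Sugar C2 and C4 have the configurations needed at C8 and C6.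

## Alternatives that were turned down

**Alternative 1:** The two C–O bonds at C8 and C1 and the 9,10-olefin are disconnected together, back to the (1(10)Z,8Z)-triene lactone A2. Forward, singlet oxygen would add as a dienophile across C8 and C1 of A2 and give the endoperoxide A1.

- For: the concerted suprafacial addition guarantees the cis-1,4 relationship of the two oxygens and the Z geometry of the new olefin, in one late step without protecting groups. On step economy at the oxygenation stage it is clearly stronger than the chosen route.
- Against: the diene of A2 is cross-conjugated with the butenolide and therefore poor towards an electrophilic oxidant, while the methyl-bearing 1(10)-olefin offers allylic hydrogens for the competing ene reaction.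
- Against: the face of attack is decided only by the ring conformation, remote from C4–C6.
- Against: after O–O cleavage two similar secondary allylic alcohols must be told apart for monotigloylation, and A1 can isomerize under base to a hydroxy enone.
- Against: A2 still needs a ten-membered ring synthesis of its own.
- Comparison: the chosen route offers C8 from the chiral pool, C1 by reagent control, and O8 and O1 differentiated from the first steps.

**Alternative 2:** The C6–C7 bond and the lactone C12–O6 bond are disconnected, back to the acyclic enol triflate epoxy aldehyde A4. Forward, under Nozaki–Hiyama–Kishi conditions the alkenylchromium from the (Z)-enol triflate would add to the C6 aldehyde, close the ten-membered ring, and the C6 alkoxide would lactonize onto the cis ester to give A3, the C1 silyl ether of 33.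

- For: ring and butenolide form in one step with all acyl groups and the epoxide in place, and A3 is one deprotection from 33. On the number of steps after ring closure and on precedent for ten-membered closures it is stronger than the chosen route.
- Against: A4 combines an epimerizable, Lewis-acid-sensitive α,β-epoxy aldehyde with two allylic esters next to the metalated carbon, where low-valent nickel can ionize allylic C–O bonds.
- Against: the alkenylmetal is tetrasubstituted and hindered.
- Against: C6 is created in the ring closure with only the adjacent epoxide to steer it, and a wrong C6 epimer cannot be corrected because lactonization follows at once.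
- Against: A4, a stereodefined tetrasubstituted enol triflate with four stereocentres, is at least as long to make as 16.
- Comparison: the chosen route closes the ring with only ethers and silyl ethers present, has C6 fixed from the sugar, and brings in the fragile esters last. The price is about fourteen steps after ring closure.

**Alternative 3:** The ten-membered ring is traced back to a decalin by reconnecting C4 and C9. Forward, the tosylhydrazone of the epoxy octalone A6 would fragment with loss of nitrogen and sulfinate, cleave the C4–C9 bond and give the cyclodecynone A5.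

- For: the ring is made by fragmentation, so there is no entropic penalty and no high dilution, and A6 comes from robust annulation chemistry. For reliability of ring formation it is the strongest of the four.
- Against: A5 holds one of the five stereocentres and lacks C14, C15, the oxygens at C5, C6 and C8 and the lactone carbons.
- Against: the later steps would need a regio- and syn-selective carbometalation of the alkyne to place C14 with Z geometry, and oxygenations at C6 and C8 that are both α to the C7 ketone and hard to tell apart.
- Against: C4, C5, C6 and C8 would have to be controlled on a flexible ring with C1 as the only handle.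
- Comparison: the chosen route sets C1, C6 and C8 in open-chain intermediates and asks the ring closure for C4 and C5 only.

Key step: step 14

## Route

Step 1
Reactants: 1 D-xylono-1,4-lactone
Product: 2 3,5-O-(4-methoxybenzylidene)-D-xylono-1,4-lactone (cis-fused 1,3-dioxane, aryl equatorial, 2-OH free)
Conditions: 4-MeOC6H4CH(OMe)2, camphorsulfonic acid (cat.), MeCN, rt, MeOH removed under reduced pressure
Reagents that add atoms: 4-methoxybenzaldehyde dimethyl acetal, COC(OC)c1ccc(OC)cc1
Why: Acid-catalysed transacetalization under thermodynamic control; only O3 and O5 are cis on the lactone and can span a six-membered acetal (O2 is trans to O3), and the aryl group takes the equatorial position, which fixes the acetal carbon.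

Step 2
Reactants: 2 3,5-O-(4-methoxybenzylidene)-D-xylono-1,4-lactone
Product: 3 2-O-(tert-butyldimethylsilyl)-3,5-O-(4-methoxybenzylidene)-D-xylono-1,4-lactone
Conditions: TBSCl, imidazole, DMF, rt
Reagents that add atoms: tert-butyldimethylsilyl chloride, CC(C)(C)[Si](C)(C)Cl
Why: Imidazole-promoted silylation of the only free hydroxyl (the future O8); the lactone α-centre is not enolized under these conditions.

Step 3
Reactants: 3 2-O-TBS-3,5-O-(4-methoxybenzylidene)-D-xylono-1,4-lactone
Product: 4 N-methoxy-N-methyl-2-O-(tert-butyldimethylsilyl)-3,5-O-(4-methoxybenzylidene)-D-xylonamide (4-OH free; sugar C1–C5 are C9–C5 of the target)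
Conditions: MeNHOMe·HCl, i-PrMgCl, THF, −20 to 0 °C
Reagents that add atoms: N,O-dimethylhydroxylamine hydrochloride, CNOC.Cl
Why: Aminolysis of the γ-lactone by the chloromagnesium amide (Weinreb amide formation) opens the ring and releases only the C6 hydroxyl (sugar O4), which is thereby distinguished from O7 and O8; the crude amide is silylated at once to forestall relactonization.

Step 4
Reactants: 4 hydroxy Weinreb amide
Product: 5 4-O-triethylsilyl ether of 4
Conditions: Et3SiCl, imidazole, DMF, 0 °C to rt
Reagents that add atoms: chlorotriethylsilane, CC[Si](Cl)(CC)CC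
Why: Silylation of the only free hydroxyl; triethylsilyl on O6 is non-chelating in the key step and is later the most labile of the three silyl ethers.

Step 5
Reactants: 5 fully protected Weinreb amide
Product: 6 2-O-(tert-butyldimethylsilyl)-4-O-(triethylsilyl)-3,5-O-(4-methoxybenzylidene)-aldehydo-D-xylose (C9 aldehyde, C8 OTBS, C6 OTES, O7/O5 acetal)
Conditions: i-Bu2AlH, THF, −78 °C
Reagents that add atoms: none
Why: Weinreb amides are reduced by i-Bu2AlH to aldehydes through the stable chelated hemiaminal; at −78 °C the benzylidene acetal is not opened.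

Step 6
Reactants: 6 C9 aldehyde; 7 methyl 2-[bis(2,2,2-trifluoroethoxy)phosphoryl]propanoate
Product: 8 methyl (Z)-2-methylbut-2-enoate (C1 ester, C9=C10 Z, C14 methyl) bearing at C8 the OTBS group and the 2-(4-methoxyphenyl)-5-(triethylsilyloxy)-1,3-dioxan-4-yl residue (C7, C6, C5)
Conditions: KN(SiMe3)2, 18-crown-6, THF, −78 °C
Reagents that add atoms: none
Why: Still–Gennari olefination; the electron-poor bis(trifluoroethyl) phosphonate makes elimination from the first adduct fast, so the kinetic (Z)-trisubstituted enoate is expected, and α-oxygenated, α-branched aldehydes are good substrates.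

Step 7
Reactants: 8 (Z)-enoate
Product: 9 (Z)-N-methoxy-N-methyl amide corresponding to 8
Conditions: MeNHOMe·HCl, i-PrMgCl, THF, −20 to 0 °C
Reagents that add atoms: N,O-dimethylhydroxylamine hydrochloride, CNOC.Cl
Why: Direct ester-to-Weinreb-amide exchange with the magnesium amide; at low temperature no conjugate addition–elimination pathway operates, so the olefin geometry should be kept.

Step 8
Reactants: 9 (Z)-Weinreb amide; 10 3-butenylmagnesium bromide
Product: 11 (Z)-enone with the C1 ketone carrying the but-3-enyl chain (C2, C3, C4, C15)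
Conditions: THF, 0 °C
Reagents that add atoms: none
Why: Grignard addition to a Weinreb amide stops at the ketone because the tetrahedral magnesium chelate survives until work-up; it forms the C1–C2 bond and brings C2–C4 and C15 as a latent methyl ketone.

Step 9
Reactants: 11 (Z)-enone
Product: 12 (1S)-allylic alcohol
Conditions: (R)-2-methyl-CBS-oxazaborolidine, catecholborane, toluene, −78 °C
Reagents that add atoms: none
Why: Corey–Bakshi–Shibata reduction; the α-methyl alkenyl group acts as the large substituent, so the (R)-oxazaborolidine should give the (1S)-alcohol under reagent control, and catecholborane does not hydroborate the terminal alkene at −78 °C.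

Step 10
Reactants: 12 (1S)-allylic alcohol
Product: 13 (1S)-tert-butyldiphenylsilyl ether of 12
Conditions: TBDPSCl, imidazole, DMAP (cat.), DMF, rt to 40 °C
Reagents that add atoms: tert-butyldiphenylsilyl chloride, CC(C)(C)[Si](Cl)(c1ccccc1)c1ccccc1
Why: Silylation of the secondary allylic alcohol; tert-butyldiphenylsilyl is the most robust of the silyl ethers and is meant to come off last.

Step 11
Reactants: 13 acetal-protected silyl ether
Product: 14 open-chain primary alcohol (C5–OH, C6 OTES, C7 OPMB, C8 OTBS, 9Z, C1 OTBDPS, terminal alkene C4=C15)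
Conditions: i-Bu2AlH, CH2Cl2, −20 to 0 °C
Reagents that add atoms: none
Why: Reductive opening of a 4-methoxybenzylidene acetal; aluminium binds the less hindered primary O5, that C–O bond ionizes and hydride traps the oxocarbenium ion, leaving PMB on the secondary O7 and a free C5 alcohol.

Step 12
Reactants: 14 alkenyl primary alcohol
Product: 15 C4 methyl ketone with C5–OH
Conditions: PdCl2 (cat.), Cu(OAc)2 (cat.), O2 (1 atm), DMA/H2O 7:1, rt
Reagents that add atoms: water, O
Why: Tsuji–Wacker oxidation; Markovnikov hydroxypalladation of the monosubstituted alkene gives the methyl ketone, the trisubstituted 9,10-olefin is inert, and the acetate-buffered copper system avoids HCl that would endanger the triethylsilyl ether.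

Step 13
Reactants: 15 keto alcohol
Product: 16 (1S,6S,7R,8S,9Z)-keto-aldehyde: C4 methyl ketone, C5 aldehyde, C6 OTES, C7 OPMB, C8 OTBS, C1 OTBDPS
Conditions: Dess–Martin periodinane, NaHCO3, CH2Cl2, 0 °C to rt
Reagents that add atoms: none
Why: Dess–Martin oxidation of the primary alcohol under buffered, non-epimerizing conditions; the ketone is untouched and the α-silyloxy aldehyde is used at once.

Step 14
Reactants: 16 keto-aldehyde
Product: 17 (1S,4R,5S,6R,7R,8S,9Z)-ten-membered cis-4,5-diol (C4 tertiary and C5 secondary carbinols; C6 OTES, C7 OPMB, C8 OTBS, C1 OTBDPS)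
Conditions: SmI2 (3 equiv, 0.1 M in THF), 16 added by syringe pump to 0.002 M, THF, rt; then aq. NH4Cl
Reagents that add atoms: none
Why: SmI2 transfers one electron to the more easily reduced C5 aldehyde; the samarium-bound ketyl adds to the C4 ketone held on the same oxophilic trivalent samarium centre, and a second equivalent of SmI2 gives the samarium diolate, which is protonated on work-up. The closest known reaction type is the SmI2-mediated intramolecular pinacol coupling of keto-aldehydes, established for five- to eight-membered rings, together with low-valent titanium pinacol closures of ten-membered and larger carbocycles. The ring closes in a 10-exo-trig mode, the ketyl carbon C5 attacking C4 of the exocyclic C=O. C4 is controlled by the bridged diolate: both oxygens sit on one samarium, and the Z-olefin on the far side of the ring makes the two three-carbon arms (C1–C3 and C6–C8) run parallel, so C3 and C6 are synclinal across the new bond and the diol should be cis (4R with 5S). C5 is controlled by the C6 stereocentre: the bulky, non-chelating triethylsilyloxy group orients anti to the ketyl C–O bond (Felkin–Anh-type, dipole-minimized), so the 5,6-anti (erythro) isomer, 5S, is expected. The step needs intramolecular over intermolecular coupling, which slow addition at high dilution secures, and reduction of the aldehyde before the ketone, which is intrinsic. It also needs no ketyl addition to the 9,10-olefin and no loss of the C6 oxygen; omitting HMPA and proton donors and using a silyl ether as a poor leaving group serve that end.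

Step 15
Reactants: 17 cis-4,5-diol
Product: 18 C5 methanesulfonate of 17 (C4–OH free)
Conditions: MsCl, Et3N, CH2Cl2, −20 °C
Reagents that add atoms: methanesulfonyl chloride, CS(=O)(=O)Cl
Why: Sulfonylation through sulfene is selective for the secondary C5 hydroxyl; the tertiary C4 hydroxyl does not react at low temperature.

Step 16
Reactants: 18 hydroxy mesylate
Product: 19 (1S,4R,5R,6S,7R,8S,9Z)-trans-4,5-epoxide
Conditions: K2CO3, MeOH, 0 °C to rt
Reagents that add atoms: none
Why: Intramolecular Williamson-type displacement (3-exo-tet); the C4 alkoxide attacks C5 from the rear, inverting C5 (S to R) and keeping C4, so the erythro diol gives the trans-epoxide, and a ten-membered ring can turn the C3–C4–C5–C6 torsion to antiperiplanar.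

Step 17
Reactants: 19 epoxide with C7 OPMB
Product: 20 C7 alcohol
Conditions: DDQ, CH2Cl2/pH 7 buffer, 0 °C
Reagents that add atoms: none
Why: Oxidative cleavage of a 4-methoxybenzyl ether by DDQ (hydride abstraction, then hydrolysis of the oxocarbenium ion); silyl ethers, the epoxide and the unactivated olefin are inert under buffered conditions.

Step 18
Reactants: 20 C7 alcohol
Product: 21 C7 ketone (C6 OTES, C8 OTBS, 4,5-epoxide)
Conditions: Dess–Martin periodinane, NaHCO3, CH2Cl2, rt
Reagents that add atoms: none
Why: Dess–Martin oxidation of a hindered secondary alcohol under neutral buffered conditions, which the β,γ-epoxy ketone tolerates; the C7 stereocentre disappears here.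

Step 19
Reactants: 21 C7 ketone
Product: 22 C6 alcohol (α-hydroxy ketone; C8 OTBS, C1 OTBDPS)
Conditions: HF·pyridine, pyridine, THF, 0 °C
Reagents that add atoms: none
Why: Buffered HF·pyridine discriminates by silyl bulk, cleaving the triethylsilyl ether far faster than the tert-butyldimethylsilyl and tert-butyldiphenylsilyl ethers; acidic fluoride avoids the alkoxide that would start epoxide migration.

Step 20
Reactants: 23 methyl 2-(dimethoxyphosphoryl)acrylate; 24 4-methoxybenzyl alcohol
Product: 25 methyl 2-(dimethoxyphosphoryl)-3-[(4-methoxybenzyl)oxy]propanoate (racemic)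
Conditions: KOt-Bu (cat.), THF, 0 °C, 23 added dropwise to 24
Reagents that add atoms: none
Why: Base-catalysed oxa-Michael addition of the alcohol to the doubly activated vinylphosphonate; the β-alkoxy phosphonate is the thermodynamically favoured adduct.

Step 21
Reactants: 25 phosphonate methyl ester
Product: 26 2-(dimethoxyphosphoryl)-3-[(4-methoxybenzyl)oxy]propanoic acid (racemic)
Conditions: Me3SnOH, ClCH2CH2Cl, 70 °C; 1 M HCl work-up
Reagents that add atoms: trimethyltin hydroxide, C[Sn](C)(C)O
Why: Me3SnOH cleaves methyl carboxylates under nearly neutral conditions, so the phosphonate-stabilized carbanion that could expel the β-alkoxide is not formed; the phosphonate methyl esters are kept.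

Step 22
Reactants: 22 α-hydroxy ketone; 26 phosphonoacetic acid
Product: 27 C6 ester of 22 with 26 (both C11 epimers)
Conditions: DCC, DMAP (cat.), CH2Cl2, 0 °C to rt
Reagents that add atoms: none
Why: Steglich esterification of the secondary hydroxyl; no alkoxide is generated, so epoxide migration and α-ketol rearrangement are avoided, and the C11 epimers are carried on together because C11 becomes trigonal.

Step 23
Reactants: 27 keto phosphonate
Product: 28 butenolide: 13-(4-methoxybenzyloxy)-4,5-epoxy-8-(TBS-oxy)-1-(TBDPS-oxy)germacra-7(11),9-dien-12,6-olide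
Conditions: LiCl, i-Pr2NEt, MeCN, rt
Reagents that add atoms: none
Why: Intramolecular Horner–Wadsworth–Emmons reaction under Masamune–Roush conditions; the lithium-chelated phosphonate, far more acidic than the ketone α-hydrogens, is deprotonated by the amine, adds to the C7 ketone in a 5-exo sense and loses phosphate to give the C7=C11 butenolide with C13 in place.

Step 24
Reactants: 28 butenolide with C8 OTBS
Product: 29 C8 alcohol
Conditions: HF·pyridine, THF, 0 °C to rt
Reagents that add atoms: none
Why: Acidic fluoride removes the tert-butyldimethylsilyl ether at C8, which lies between two trigonal carbons, much faster than the tert-butyldiphenylsilyl ether at C1; no alkoxide is formed, which disfavours relactonization from O6 to O8.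

Step 25
Reactants: 29 C8 alcohol
Product: 30 C8 tiglate
Conditions: tigloyl chloride, Et3N, DMAP (cat.), CH2Cl2, 0 °C
Reagents that add atoms: (E)-2-methylbut-2-enoyl chloride, C/C=C(\C)C(=O)Cl
Why: Acylation of the secondary allylic alcohol with the acid chloride under nucleophilic catalysis; the tiglate is the stable (E) isomer, so no geometric scrambling is expected.

Step 26
Reactants: 30 C13 PMB ether
Product: 31 C13 alcohol
Conditions: DDQ, CH2Cl2/pH 7 buffer, rt
Reagents that add atoms: none
Why: DDQ cleavage of the primary 4-methoxybenzyl ether; the electron-poor allylic alcohol formed should not be oxidized further.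

Step 27
Reactants: 31 C13 alcohol
Product: 32 C13 acetate (the 1-O-tert-butyldiphenylsilyl ether of the target)
Conditions: Ac2O, pyridine, DMAP (cat.), CH2Cl2, 0 °C
Reagents that add atoms: acetic anhydride, CC(=O)OC(C)=O
Why: Standard acetylation of the primary alcohol; the only other hydroxyl, at C1, is still silylated.

Step 28
Reactants: 32 silyl ether of the target
Product: 33 target, (1S,4R,5R,6S,8S,9Z)-13-acetoxy-4,5-epoxy-1-hydroxy-8-tigloyloxygermacra-7(11),9-dien-12,6-olide
Conditions: Bu4NF, AcOH (1:1), THF, 0 °C to rt
Reagents that add atoms: none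
Why: Fluoride cleavage of the silyl ether with acetic acid buffering, which suppresses alkoxide-driven acyl migration from O8 to O1 and ester cleavage; the epoxide is stable to buffered fluoride.

## Compound list

1 | D-xylono-1,4-lactone | O=C1[C@H](O)[C@@H](O)[C@@H](CO)O1 | starting material
2 | 3,5-O-(4-methoxybenzylidene)-D-xylono-1,4-lactone | O=C1[C@H](O)[C@H]2O[C@@H](c3ccc(OC)cc3)OC[C@H]2O1 | intermediate
3 | 2-O-(tert-butyldimethylsilyl)-3,5-O-(4-methoxybenzylidene)-D-xylono-1,4-lactone | O=C1[C@H](O[Si](C)(C)C(C)(C)C)[C@H]2O[C@@H](c3ccc(OC)cc3)OC[C@H]2O1 | intermediate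
4 | N-methoxy-N-methyl-2-O-(tert-butyldimethylsilyl)-3,5-O-(4-methoxybenzylidene)-D-xylonamide | CON(C)C(=O)[C@H](O[Si](C)(C)C(C)(C)C)[C@H]1O[C@@H](c2ccc(OC)cc2)OC[C@H]1O | intermediate
5 | 4-O-triethylsilyl ether of 4 | CON(C)C(=O)[C@H](O[Si](C)(C)C(C)(C)C)[C@H]1O[C@@H](c2ccc(OC)cc2)OC[C@H]1O[Si](CC)(CC)CC | intermediate
6 | 2-O-(tert-butyldimethylsilyl)-4-O-(triethylsilyl)-3,5-O-(4-methoxybenzylidene)-aldehydo-D-xylose | O=C[C@H](O[Si](C)(C)C(C)(C)C)[C@H]1O[C@@H](c2ccc(OC)cc2)OC[C@H]1O[Si](CC)(CC)CC | intermediate
7 | methyl 2-[bis(2,2,2-trifluoroethoxy)phosphoryl]propanoate | COC(=O)C(C)P(=O)(OCC(F)(F)F)OCC(F)(F)F | starting material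
8 | methyl (Z)-enoate (C1 ester, 9Z, C8 OTBS, C6 OTES, O7/O5 acetal) | COC(=O)/C(C)=C\[C@H](O[Si](C)(C)C(C)(C)C)[C@H]1O[C@@H](c2ccc(OC)cc2)OC[C@H]1O[Si](CC)(CC)CC | intermediate
9 | (Z)-N-methoxy-N-methyl amide corresponding to 8 | CON(C)C(=O)/C(C)=C\[C@H](O[Si](C)(C)C(C)(C)C)[C@H]1O[C@@H](c2ccc(OC)cc2)OC[C@H]1O[Si](CC)(CC)CC | intermediate
10 | 3-butenylmagnesium bromide | C=CCC[Mg]Br | starting material
11 | (Z)-enone (C1 ketone with but-3-enyl chain) | C=CCCC(=O)/C(C)=C\[C@H](O[Si](C)(C)C(C)(C)C)[C@H]1O[C@@H](c2ccc(OC)cc2)OC[C@H]1O[Si](CC)(CC)CC | intermediate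
12 | (1S)-allylic alcohol | C=CCC[C@H](O)/C(C)=C\[C@H](O[Si](C)(C)C(C)(C)C)[C@H]1O[C@@H](c2ccc(OC)cc2)OC[C@H]1O[Si](CC)(CC)CC | intermediate
13 | (1S)-tert-butyldiphenylsilyl ether of 12 | C=CCC[C@H](O[Si](c1ccccc1)(c1ccccc1)C(C)(C)C)/C(C)=C\[C@H](O[Si](C)(C)C(C)(C)C)[C@H]1O[C@@H](c2ccc(OC)cc2)OC[C@H]1O[Si](CC)(CC)CC | intermediate
14 | open-chain primary alcohol (C5–OH, C6 OTES, C7 OPMB, C8 OTBS, C1 OTBDPS, terminal alkene) | C=CCC[C@H](O[Si](c1ccccc1)(c1ccccc1)C(C)(C)C)/C(C)=C\[C@H](O[Si](C)(C)C(C)(C)C)[C@@H](OCc1ccc(OC)cc1)[C@H](O[Si](CC)(CC)CC)CO | intermediate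
15 | C4 methyl ketone with C5–OH | CC(=O)CC[C@H](O[Si](c1ccccc1)(c1ccccc1)C(C)(C)C)/C(C)=C\[C@H](O[Si](C)(C)C(C)(C)C)[C@@H](OCc1ccc(OC)cc1)[C@H](O[Si](CC)(CC)CC)CO | intermediate
16 | (1S,6S,7R,8S,9Z)-keto-aldehyde (C4 methyl ketone, C5 aldehyde) | CC(=O)CC[C@H](O[Si](c1ccccc1)(c1ccccc1)C(C)(C)C)/C(C)=C\[C@H](O[Si](C)(C)C(C)(C)C)[C@@H](OCc1ccc(OC)cc1)[C@H](O[Si](CC)(CC)CC)C=O | intermediate
17 | (1S,4R,5S,6R,7R,8S,9Z)-ten-membered cis-4,5-diol | C[C@@]1(O)CC[C@H](O[Si](c2ccccc2)(c2ccccc2)C(C)(C)C)/C(C)=C\[C@H](O[Si](C)(C)C(C)(C)C)[C@@H](OCc2ccc(OC)cc2)[C@H](O[Si](CC)(CC)CC)[C@@H]1O | intermediate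
18 | C5 methanesulfonate of 17 | C[C@@]1(O)CC[C@H](O[Si](c2ccccc2)(c2ccccc2)C(C)(C)C)/C(C)=C\[C@H](O[Si](C)(C)C(C)(C)C)[C@@H](OCc2ccc(OC)cc2)[C@H](O[Si](CC)(CC)CC)[C@@H]1OS(C)(=O)=O | intermediate
19 | (1S,4R,5R,6S,7R,8S,9Z)-trans-4,5-epoxide | C[C@@]12CC[C@H](O[Si](c3ccccc3)(c3ccccc3)C(C)(C)C)/C(C)=C\[C@H](O[Si](C)(C)C(C)(C)C)[C@@H](OCc3ccc(OC)cc3)[C@H](O[Si](CC)(CC)CC)[C@H]1O2 | intermediate
20 | C7 alcohol | C[C@@]12CC[C@H](O[Si](c3ccccc3)(c3ccccc3)C(C)(C)C)/C(C)=C\[C@H](O[Si](C)(C)C(C)(C)C)[C@@H](O)[C@H](O[Si](CC)(CC)CC)[C@H]1O2 | intermediate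
21 | C7 ketone | C[C@@]12CC[C@H](O[Si](c3ccccc3)(c3ccccc3)C(C)(C)C)/C(C)=C\[C@H](O[Si](C)(C)C(C)(C)C)C(=O)[C@H](O[Si](CC)(CC)CC)[C@H]1O2 | intermediate
22 | C6 alcohol (α-hydroxy ketone) | C[C@@]12CC[C@H](O[Si](c3ccccc3)(c3ccccc3)C(C)(C)C)/C(C)=C\[C@H](O[Si](C)(C)C(C)(C)C)C(=O)[C@H](O)[C@H]1O2 | intermediate
23 | methyl 2-(dimethoxyphosphoryl)acrylate | C=C(C(=O)OC)P(=O)(OC)OC | starting material
24 | 4-methoxybenzyl alcohol | COc1ccc(CO)cc1 | starting material
25 | methyl 2-(dimethoxyphosphoryl)-3-[(4-methoxybenzyl)oxy]propanoate (racemic) | COC(=O)C(COCc1ccc(OC)cc1)P(=O)(OC)OC | intermediate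
26 | 2-(dimethoxyphosphoryl)-3-[(4-methoxybenzyl)oxy]propanoic acid (racemic) | OC(=O)C(COCc1ccc(OC)cc1)P(=O)(OC)OC | intermediate
27 | C6 ester of 22 with 26 (both C11 epimers) | C[C@@]12CC[C@H](O[Si](c3ccccc3)(c3ccccc3)C(C)(C)C)/C(C)=C\[C@H](O[Si](C)(C)C(C)(C)C)C(=O)[C@H](OC(=O)C(COCc3ccc(OC)cc3)P(=O)(OC)OC)[C@H]1O2 | intermediate
28 | butenolide with C13 OPMB, C8 OTBS, C1 OTBDPS | CC(C)(C)[Si](C)(C)O[C@H]1/C=C(/C)[C@@H](O[Si](c2ccccc2)(c2ccccc2)C(C)(C)C)CC[C@@]2(C)O[C@@H]2[C@H]2OC(=O)C(COCc3ccc(OC)cc3)=C12 | intermediate
29 | C8 alcohol | O[C@H]1/C=C(/C)[C@@H](O[Si](c2ccccc2)(c2ccccc2)C(C)(C)C)CC[C@@]2(C)O[C@@H]2[C@H]2OC(=O)C(COCc3ccc(OC)cc3)=C12 | intermediate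
30 | C8 tiglate | C/C=C(\C)C(=O)O[C@H]1/C=C(/C)[C@@H](O[Si](c2ccccc2)(c2ccccc2)C(C)(C)C)CC[C@@]2(C)O[C@@H]2[C@H]2OC(=O)C(COCc3ccc(OC)cc3)=C12 | intermediate
31 | C13 alcohol | C/C=C(\C)C(=O)O[C@H]1/C=C(/C)[C@@H](O[Si](c2ccccc2)(c2ccccc2)C(C)(C)C)CC[C@@]2(C)O[C@@H]2[C@H]2OC(=O)C(CO)=C12 | intermediate
32 | C13 acetate, 1-O-tert-butyldiphenylsilyl ether of the target | C/C=C(\C)C(=O)O[C@H]1/C=C(/C)[C@@H](O[Si](c2ccccc2)(c2ccccc2)C(C)(C)C)CC[C@@]2(C)O[C@@H]2[C@H]2OC(=O)C(COC(C)=O)=C12 | intermediate
33 | (1S,4R,5R,6S,8S,9Z)-13-acetoxy-4,5-epoxy-1-hydroxy-8-tigloyloxygermacra-7(11),9-dien-12,6-olide | C/C=C(\C)C(=O)O[C@H]1/C=C(/C)[C@@H](O)CC[C@@]2(C)O[C@@H]2[C@H]2OC(=O)C(COC(C)=O)=C12 | target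

## Step count and least certain steps

Total: 28 steps. Longest linear sequence: 26 steps (steps 1–19 and 22–28, from 1). The phosphonate acid 26 is a two-step branch (steps 20–21).

**Step 14 (key step).**
- The ten-membered closure may be slower than intermolecular pinacol dimerization or than simple reduction of the aldehyde, because nothing but the Z-olefin preorganizes the chain.
- The C5 ketyl may add in a 5-exo sense to the 9,10-olefin.
- Diastereoselection may fail in two ways: an antiperiplanar arrangement of C3 and C6 in the bridged transition state would give the trans-diol, and attack on the other ketyl face would give the wrong facial sense relative to C6.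
- Fallback, from 16 back to 19: low-valent titanium (TiCl3(DME)1.5, Zn–Cu, DME, rt, high dilution), a pinacol coupling known to close ten-membered and larger rings and to favour trans-diols there, should give the trans-4,5-diol F1. Thiocarbonyldiimidazole converts it into the cyclic thiocarbonate F2. Corey–Winter elimination (1,3-dimethyl-2-phenyl-1,3,2-diazaphospholidine, THF, 40 °C) is stereospecific and gives the (4E,9Z)-diene F3. Epoxidation of the more electron-rich 4,5-olefin with mCPBA and NaHCO3 from the outer face, anti to the C6 silyl ether, returns to 19. In this fallback the epoxide face depends on the ring conformation and is not secured.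

**Step 23.**
- The phosphonate anion may expel the β-PMB oxide (retro-oxa-Michael) before it adds to the hindered ketone.
- The base may epimerize C8, or open the epoxide through the C6 enolate.
- Fallback, from 22 back to 32: C13 is introduced by cross-coupling after the ring is made. Steglich esterification of 22 with bromo(diethoxyphosphoryl)acetic acid gives the bromophosphonate ester F4. Its Horner–Wadsworth–Emmons closure (LiCl, i-Pr2NEt) gives the α-bromobutenolide F5. Stille coupling with Bu3SnCH2OH (Pd(PPh3)4, dioxane, 80 °C), done before any allylic ester is present, gives the C13 alcohol F6. Acetylation gives the acetate F7, HF·pyridine gives the C8 alcohol F8, and tigloyl chloride returns to 32.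

**Step 16.**
- The ring must turn the C3–C4–C5–C6 torsion from synclinal to antiperiplanar before O4 can displace the mesylate. If this is slow, base-induced silyl migration from O6 to O4 or elimination of the mesylate may take over.
- Fallback, from 17 directly to 19: Mitsunobu cyclodehydration (PPh3, DIAD, toluene) activates the secondary C5 hydroxyl as an oxyphosphonium ion under neutral conditions, with the same inversion at C5 and without a free alkoxide. This fallback makes no new compound (entry F0).

**Step 9.**
- Facial selectivity may be poor because the Z-β-substituent twists the enone out of plane and the C8 stereocentre may be mismatched with the catalyst.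
- The Z-enone may isomerize to E before reduction.
- Fallback, from 11 back to 12: Luche reduction (NaBH4, CeCl3·7H2O, MeOH, −78 °C) gives both C1 epimers, which are separated. The unwanted (1R)-alcohol F9 is inverted by Mitsunobu esterification with 4-nitrobenzoic acid to the (1S)-4-nitrobenzoate F10, and methanolysis (K2CO3, MeOH) gives 12.

## Further compounds

F1 | step 14 | trans-4,5-diol, (4S,5S), the C4 epimer of 17 | C[C@]1(O)CC[C@H](O[Si](c2ccccc2)(c2ccccc2)C(C)(C)C)/C(C)=C\[C@H](O[Si](C)(C)C(C)(C)C)[C@@H](OCc2ccc(OC)cc2)[C@H](O[Si](CC)(CC)CC)[C@@H]1O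
F2 | step 14 | 4,5-cyclic thiocarbonate of F1 | C[C@]12CC[C@H](O[Si](c3ccccc3)(c3ccccc3)C(C)(C)C)/C(C)=C\[C@H](O[Si](C)(C)C(C)(C)C)[C@@H](OCc3ccc(OC)cc3)[C@H](O[Si](CC)(CC)CC)[C@@H]1OC(=S)O2
F3 | step 14 | (4E,9Z)-cyclodecadiene with C6 OTES, C7 OPMB, C8 OTBS, C1 OTBDPS | C/C1=C\[C@@H](O[Si](CC)(CC)CC)[C@H](OCc2ccc(OC)cc2)[C@@H](O[Si](C)(C)C(C)(C)C)/C=C(/C)[C@@H](O[Si](c2ccccc2)(c2ccccc2)C(C)(C)C)CC1
F4 | step 23 | C6 bromo(diethoxyphosphoryl)acetate of 22 | C[C@@]12CC[C@H](O[Si](c3ccccc3)(c3ccccc3)C(C)(C)C)/C(C)=C\[C@H](O[Si](C)(C)C(C)(C)C)C(=O)[C@H](OC(=O)C(Br)P(=O)(OCC)OCC)[C@H]1O2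
F5 | step 23 | 11-bromobutenolide with C8 OTBS, C1 OTBDPS | CC(C)(C)[Si](C)(C)O[C@H]1/C=C(/C)[C@@H](O[Si](c2ccccc2)(c2ccccc2)C(C)(C)C)CC[C@@]2(C)O[C@@H]2[C@H]2OC(=O)C(Br)=C12
F6 | step 23 | C13 alcohol with C8 OTBS, C1 OTBDPS | CC(C)(C)[Si](C)(C)O[C@H]1/C=C(/C)[C@@H](O[Si](c2ccccc2)(c2ccccc2)C(C)(C)C)CC[C@@]2(C)O[C@@H]2[C@H]2OC(=O)C(CO)=C12
F7 | step 23 | C13 acetate with C8 OTBS, C1 OTBDPS | CC(C)(C)[Si](C)(C)O[C@H]1/C=C(/C)[C@@H](O[Si](c2ccccc2)(c2ccccc2)C(C)(C)C)CC[C@@]2(C)O[C@@H]2[C@H]2OC(=O)C(COC(C)=O)=C12
F8 | step 23 | C13 acetate with C8 OH, C1 OTBDPS | O[C@H]1/C=C(/C)[C@@H](O[Si](c2ccccc2)(c2ccccc2)C(C)(C)C)CC[C@@]2(C)O[C@@H]2[C@H]2OC(=O)C(COC(C)=O)=C12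
F0 | step 16 | none | none
F9 | step 9 | (1R)-allylic alcohol, the C1 epimer of 12 | C=CCC[C@@H](O)/C(C)=C\[C@H](O[Si](C)(C)C(C)(C)C)[C@H]1O[C@@H](c2ccc(OC)cc2)OC[C@H]1O[Si](CC)(CC)CC
F10 | step 9 | (1S)-4-nitrobenzoate of 12 | C=CCC[C@H](OC(=O)c1ccc(cc1)[N+](=O)[O-])/C(C)=C\[C@H](O[Si](C)(C)C(C)(C)C)[C@H]1O[C@@H](c2ccc(OC)cc2)OC[C@H]1O[Si](CC)(CC)CC
A1 | alternative 1 | 8,1-endoperoxide of the butenolide macrocycle | O1[C@H]2/C=C(/C)[C@@H](O1)CC[C@@]3(C)O[C@@H]3[C@H]3OC(=O)C(COC(C)=O)=C23
A2 | alternative 1 | (1(10)Z,8Z)-13-acetoxy-4,5-epoxygermacra-1(10),7(11),8-trien-12,6-olide | C/C1=C/CC[C@@]2(C)O[C@@H]2[C@H]2OC(=O)C(COC(C)=O)=C2/C=C\1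
A3 | alternative 2 | C1 tert-butyldimethylsilyl ether of the target | C/C=C(\C)C(=O)O[C@H]1/C=C(/C)[C@@H](O[Si](C)(C)C(C)(C)C)CC[C@@]2(C)O[C@@H]2[C@H]2OC(=O)C(COC(C)=O)=C12
A4 | alternative 2 | acyclic C7 (Z)-enol triflate with C12 methyl ester, C13 acetate, C8 tiglate, C1 OTBS and the 4,5-epoxy C6 aldehyde | C/C=C(\C)C(=O)O[C@H](/C(OS(=O)(=O)C(F)(F)F)=C(\COC(C)=O)C(=O)OC)/C=C(/C)[C@@H](O[Si](C)(C)C(C)(C)C)CC[C@@]1(C)O[C@@H]1C=O
A5 | alternative 3 | ten-membered ynone with C4 ketone, C9–C10 alkyne, C1 silyl ether and C7 dioxolane | O=C1CC[C@H](O[Si](C)(C)C(C)(C)C)C#CCC2(OCCO2)CC1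
A6 | alternative 3 | 4,9-epoxydecalin-10-one with C1 OTBS and C7 dioxolane (epoxide face left open; both fragment to A5) | O=C1[C@@H](O[Si](C)(C)C(C)(C)C)CCC23CCC4(OCCO4)CC12O3
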